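The constants are made up; the result is computed.

Which way of charging Q and X leaves the most D in the flask when the run ends?

| setting | grey | amber | ochre | green | red |
|---|---|---|---|---|---|
| Q | 0.10 M | 0.10 M | 0.10 M (fed, over 20 min) | 0.10 M | 0.10 M |
| X | 1.20 equiv (fed, over 80 min) | 1.20 equiv | 1.20 equiv | 1.20 equiv | 1.20 equiv (fed, over 80 min) |
| time | 1.5 h | 1.5 h | 1.5 h | 1.5 h | 1.5 h |
| remark | the addition at 70 °C, then warmed to 100 °C; the feed brings no volume worth counting | everything together at the start | all else is in the flask from the start; the feed brings no volume worth counting | everything together at the start at 70 °C, warmed to 100 °C at 80 min | all else is in the flask from the start; the feed brings no volume worth counting |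
| temperature |  | 100 °C | 100 °C |  | 100 °C |

    Q + X → E + J (k1 = 0.020 /M/s, Ea1 = 59.0 kJ/mol)
    Q + J → Q.J (k2 = 0.0064 /M/s, Ea2 = 68.0 kJ/mol)
    X + D → Z + J (k3 = 3.8 × 10⁻⁴ /M/s, Ea3 = 74.0 kJ/mol)
    X ⇌ L (K4 = 1.5, k4 = 0.0065 /s, Ea4 = 110 kJ/mol, ΔH4 = −11.0 kJ/mol)
    X + E → D + J (k5 = 0.0080 /M/s, Ea5 = 85.0 kJ/mol)
    (constants at 100 °C)

- the flask that comes out highest in amount of D, in percent of the Q charged; "all alike" if 1.5 percentage points covers them all (grey / amber / ochre / green / red / all alike)
- amount of D at the end, in percent of the Q charged, grey
- amount of D at the end, in percent of the Q charged, amber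
- amount of D at the end, in percent of the Q charged, ochre
- amount of D at the end, in percent of the Q charged, green
- amount of D at the end, in percent of the Q charged, red

- all constants are for 100 °C and move with temperature by the activation energies and enthalpies

D is made from E by X, while Q competes for the same X, so we compare the two rates at one moment:

rate of X + E / rate of Q + X = (cE/cQ) / h, with h = 0.020 /M/s / 0.0080 /M/s = 2.50

We call h the handover ratio, the value of cE/cQ at which X is shared evenly between Q and E; it is the inverse of a selectivity factor. If X made no choice, h would be 1, so that is the zero of our scale. Here X favours Q, and E must outnumber Q by h before D gains the upper hand. Free cX stands in both rates and cancels, so neither L nor the feed enters h.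

Next we ask when each flask gets there. We take a ladder of clocks at 100 °C, with the free share of the X charge:

X ⇌ L relaxes: 92.3 s, leaving a free share of 40.0 %, so cX = 0.0480 M

Q against X: 17.4 min

E against X: 43.4 min

D against X: 15.2 h

The equilibrium is set long before Q reacts. E has time to react within the run, whereas D hardly reacts further, so we leave Z out.

In amber and ochre, Q's clock is short against the run, so both should pass h early. In red, X comes in over 80 min, longer than Q's clock, and that clock counts the whole X charge, which red has received when the feed ends; so we expect cE/cQ to climb later there than in amber, with 10.0 min of run left after the feed.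

The cold flasks fall further behind. At 70 °C, h rises to 5.20, and Q's clock stretches to 91.5 min. We expect the order amber, ochre, red, then green and grey.

The forecast named amber, with D at 29 % in amber, 27.5 % in ochre, 16 % in red, 12 % in green and 9.5 % in grey, holding that “slow X dosing starves step 5”.

D ends at 28.5 % in amber, 26.7 % in ochre, 17.2 % in red, 9.59 % in green and 7.72 % in grey, so amber comes out highest. After 15.0 h, amber holds 47.6 % of D and grey 46.8 %. At the end of the run, with h taken at 100 °C, (cE/cQ)/h reads 7.18 in amber, 4.48 in ochre, 1.42 in red, 0.881 in green and 0.560 in grey, the same order as D.

Now take grey with 3.00 equiv of X. Its h is unchanged, and with E at 50.2 % and Q at 5.36 % at the end, (cE/cQ)/h reads 3.75, past the handover. The computed D in that flask is 33.0 %.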